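(The earlier runs and the new flask are calculated with constants of no real substance, and the scatter is random.)

The time of reading is the first setting to weigh, since the three flasks below are read after 3.0 h, while the spring run goes from 28.2 % at 4.00 h to 29.5 % at 30.0 h and the autumn run from 19.6 % at 0.667 h to 19.7 % at 8.00 h, so the level rather than the clock is the thing to reckon. The doubt lies with south-west, read sooner than the first spring reading, though at 25 °C against 20 °C.

| flask | E | G | temperature | remark | time |
|---|---|---|---|---|---|
| spring | 0.070 M | 1.05 equiv | 20 °C | run made earlier |  |
| autumn | 0.11 M | 1.05 equiv | 45 °C | run made earlier |  |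
| south | 0.050 M | 1.05 equiv | 65 °C |  | 3.0 h |
| south-west | 0.050 M | 1.05 equiv | 25 °C |  | 3.0 h |
| south-east | 0.050 M | 1.05 equiv | 45 °C |  | 3.0 h |

- spring (time / h: X / %): 4.00: 28.2; 10.0: 28.0; 20.0: 29.4; 30.0: 29.5
- autumn (time / h: X / %): 0.667: 19.6; 1.33: 19.4; 4.00: 20.3; 8.00: 19.7

(each reading ± 0.5 percentage points)



- which flask leads in amount of X, in percent of the E charged ("all alike" within 1.5 percentage points) (south / south-west / south-east / all alike)
- how much X is there at the end, in percent of the E charged: south
- how much X is there at the end, in percent of the E charged: south-west
- how much X is there at the end, in percent of the E charged: south-east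

A level that stands still in a closed flask is taken here as a balance, E + G ⇌ X, and its measure is the plateau quotient, an apparent equilibrium constant: cX over cE·cG, with cE and cG what remains of each charge once cX is subtracted. The mean levels, 28.8 % and 19.8 %, give as readings:

K at 20 °C = 7.57 /M

K at 45 °C = 2.62 /M

Temperature is the second setting: warming lowers the quotient, and the two readings put the heat released at 32.9 kJ/mol, which carries the quotient to the new flasks by the van 't Hoff relation:

K at 25 °C = 6.04 /M

K at 45 °C = 2.62 /M

K at 65 °C = 1.26 /M

This last figure, the plateau quotient reckoned for south, is the number to carry. Concentration is the third setting: two species joining into one lose ground on dilution, so 0.050 M counts against X. The equivalents of G, the fourth, stand at 1.05 equiv in every flask and drop out of the comparison. With c the charge of E and e the equivalents, the fraction f turned into X solves: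

f = K·c·(1 − f)(e − f)

This reckoning gives 20.4 % for south-west, 11.0 % for south-east and 5.87 % for south, with south-west ahead.

The forecast, which says “I read each plateau as an equilibrium”, names south-west as leader, with 20.5 % there, 11.2 % in south-east and 6 % in south, each slightly above the reckoning here .

The flasks give 20.2 % in south-west, 10.8 % in south-east and 5.68 % in south, so south-west leads.

    E → Q (k = 5.20 /h, Ea = 88.0 kJ/mol)
    G → Z (k = 1.90 /h, Ea = 96.0 kJ/mol)
    E ⇌ D (K = 31.0, k = 0.490 /h, Ea = 83.0 kJ/mol, ΔH = 26.0 kJ/mol)
    Q + Z ⇌ X (K = 6.70 /M, k = 23.0 /M/h, Ea = 46.0 kJ/mol, ΔH = −35.0 kJ/mol)
    (constants at 25 °C)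

The level in south is a balance of X with Q and Z and not a stall: after 3.00 h E stands at 0 % and G at 0 %, the remainders of the charges standing as Q at 90.8 %, D at 3.54 % and Z at 0.0497 M, and with the back reaction of X to Q + Z struck out south gives 95.3 % in place of 5.68 %, which makes that back reaction the main reason for this level. Taken with those remainders in place of cE and cG, the result in south returns a quotient of 1.21 /M beside the reckoned 1.26 /M. Put into the neighbour of south charged with 4.20 equiv of G, 1.26 /M gives 20.1 %, and that flask holds 19.4 %.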